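## Structural features

The target 14 is a 2,3-dihydro-1-benzofuran-6(5H)-one. A dihydrofuran ring (O1, C2, C3, C3a, C7a) is fused along the C3a–C7a bond to a six-membered cyclohexa-2,4-dienone ring (C3a=C4, C5, C6=O, C7=C7a). C2 carries the 3,4,5-trimethoxyphenyl group and C3 the methyl group; these neighbouring stereocentres are both S, and the two substituents are trans. The third stereocentre, C5 (R), is quaternary and bears allyl and methoxy. It lies next to the C6 carbonyl, is separated from C3 by the C3a=C4 double bond, and has its allyl group on the ring face of the C2 aryl group. Because O1 is bound to C7a, the C6 carbonyl is a vinylogous ester (O1–C7a=C7–C6=O), whereas C5 is at the oxidation level of an ordinary ketone carbon. Fragile points are: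
- the dienone, which aromatises if a C5 substituent is lost or shifted, and whose allyl group can migrate by [3,3] shifts on heating or at the alkoxide stage;
- the benzylic C2–O1 bond to an electron-rich aryl group, which is acid-labile;
- the C3–H bond once the carbocycle is at the quinone level.

The real difficulty is to build a non-aromatic, oxygenated six-membered ring with a quaternary stereocentre remote from the C2/C3 pair. The key step uses the position of O1: C7a is ortho to the side-chain carbon C3a and β to the C6 carbonyl. This is the site at which a hydroxyl tethered through C3 and C2 adds to the ortho-quinone of a 4-alkylcatechol, and C5 and C6 are then the two catechol oxygens.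

## Logic of the disconnections

14 ⇒ 13. The O–CH3 bond at C5 is cut. The methyl ether plays no part in any ring-forming event, and its removal exposes a tertiary α-hydroxy ketone, the retron of a carbonyl addition. The gain is small in atoms but large in logic. The forward methylation must work on a hindered neutral hydroxyl, because the alkoxide of 13 is a 3-oxido-1,5-diene (allyl–C5–C4=C3a) set up for an anionic oxy-Cope shift. It must also leave the vinylogous-ester oxygen at C6 alone.

13 ⇒ 9 + 12. The C5–CH2 bond of the allyl group is cut. This removes the only quaternary stereocentre and leaves a flat ring in which C5 and C6 are both carbonyl carbons. The forward step must add allyl 1,2 and not in a conjugate sense, at C5 and not at C6, and on the face opposite the C3 methyl group. The first two demands are met by a closed transition state of an allylboron reagent and by the electronic difference between the two carbonyls. The third needs a chiral catalyst to reinforce a weak substrate bias.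

12 ⇒ 10 + 11. The B–C bond is cut. The pinacol ester does not exchange its diol under mild conditions, so the open-chain diisopropyl ester is needed and is made from two bulk chemicals. The only demand is mono-addition at low temperature.

9 ⇒ 6 (through 8 and 7). The O1–C7a bond is cut and the carbocycle is returned to the catechol level. This takes away the heterocycle and the third ring oxygen in one move and leaves two benzene rings joined by a two-carbon chain that already carries both stereocentres. The forward step must oxidise the catechol ring of 6 and make the secondary hydroxyl add at the correct ortho carbon before the transient quinone 7 tautomerises or is hydrated. It must then oxidise 8 once more without enolisation at C3.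

6 ⇒ 5. The two O–CH2Ph bonds are cut (protecting groups). A free catechol would not survive the basic palladium step or the ruthenium step. Benzyl ethers are cleaved under neutral conditions, which the acid-sensitive trimethoxybenzylic alcohol requires. The demand is hydrogenolysis of the aryl benzyl ethers without loss of the benzylic C1 hydroxyl.

5 ⇒ 4. The C1–H bond of the carbinol is cut. Both stereocentres then derive from one configurationally labile α-aryl ketone. The forward reduction must be faster for one enantiomer of 4 than for the other while the two interconvert (dynamic kinetic resolution). It must deliver hydride anti to the α-aryl group so that the like (1S,2S) pair results.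

4 ⇒ 2 + 3. The bond between the α-carbon and the dioxygenated aryl ring is cut. This divides the skeleton into two cheap aromatic pieces. The forward step must mono-arylate a propiophenone enolate with an electron-rich aryl bromide.

2 ⇒ 1. The two benzyl–oxygen bonds are cut. This is a routine double etherification with no selectivity demand.

## Other disconnections considered

Alternative 1: The six-membered ring is cut at C5–C6, C6–C7 and C3a–C7a, and the dihydrofuran at O1–C7a.
- Forward key step: a vinylketene, generated from an unsaturated acid chloride and Et3N, undergoes [2+2] cycloaddition with an ethoxy-substituted alkyne. The cyclobutenone opens in a 4π step to a dienylketene, and a 6π electrocyclisation gives (6R)-6-allyl-3-ethoxy-6-methoxy-4-[(2S,3S)-3-(tert-butyldimethylsilyloxy)-3-(3,4,5-trimethoxyphenyl)propan-2-yl]cyclohexa-2,4-dien-1-one A1. The fully substituted terminus cannot tautomerise to a phenol. Desilylation and addition–elimination of the freed hydroxyl at the ethoxy-bearing carbon would then give 14.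
- In its favour: allyl and methoxy are in place before the ring exists, so there is no late methylation of a hindered alcohol and no quinone. The regiochemistry of the ketene–alkoxyalkyne union is dependable, and the final O1–C7a closure is a secure vinylogous transesterification.
- Against it here: C5 is created in the electrocyclisation. Its configuration depends on the enol-ether geometry of the vinylketene and on the sense of rotation, which only the remote side-chain stereocentres could influence. The pendant allyl alkene can also intercept the ketene in an intramolecular [2+2] reaction. The acyclic precursor (stereodiad, tetrasubstituted enol ether, acid chloride) would need many steps.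
- Comparison: on structure the alternative is the better plan, since it never passes through an ortho-quinone or a free tertiary ketol. On control of C5 the two plans are equal in lacking strong substrate control, but the chosen plan can add an external chiral catalyst and separate epimers at a stable stage. On step economy the chosen plan, with seven linear steps, should be clearly shorter.

Alternative 2: The C3–C3a bond is cut and the C3 methyl group is read as the degraded carbonyl carbon of a flavanone.
- Forward key step: PhI(OAc)2 with HC(OMe)3 and H2SO4 converts the (2S)-flavanone precursor into its enol ether and adds iodine at C3. The fused aryl carbon then shifts from C4 to C3 as iodobenzene leaves, and the old carbonyl carbon ends as an ester in methyl (2S,3S)-6-(benzyloxy)-5-methoxy-2-(3,4,5-trimethoxyphenyl)-2,3-dihydro-1-benzofuran-3-carboxylate A2.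
- In its favour: O1–C7a exists from the start, C2 is carried through, and the trans relationship follows from the migration and is thermodynamically backed. The reagents are cheap and the intermediates are stable, aromatic and easy to purify.
- Against it here: the electron-rich C2 aryl group is itself a good migrating group, which opens the competing 2,3-shift to an isoflavone. The strongly acidic medium can ionise or open the C2–O1 bond and erode the configuration. An enantiopure flavanone is not trivial to obtain. Three further steps turn the ester into the methyl group. The arene of A2 must then still be dearomatised with C–C bond formation at the methoxy-bearing C5, for which the realistic path is oxidation to 9 and the same endgame as the chosen plan.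
- Comparison: on the C2/C3 pair the two plans are equal, each setting it in one step. On stability of intermediates the alternative is better. On mechanism it carries a chemoselectivity risk that the chosen key step does not. On step economy it is longer and leaves the C5 problem untouched.

Alternative 3: The C2–C3 bond is cut.
- Forward key step: Rh2(R-PTTL)4 (or its enantiomer) decomposes an ortho-benzyloxy aryldiazoacetate. The donor/acceptor carbene inserts into the benzylic ether C–H bond in a 1,5 sense to give methyl (2S,3R)-5,6-bis(methoxymethoxy)-2-(3,4,5-trimethoxyphenyl)-2,3-dihydro-1-benzofuran-3-carboxylate A3, the cis isomer. Base epimerisation at C3, conversion of the ester into a methyl group and acetal removal would lead to 8 and, after oxidation, to 9.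
- In its favour: a catalytic asymmetric C–C bond formation with strong precedent for exactly this ring system. The heterocycle is closed on an aromatic ring, so the quinone is reached by simple catechol oxidation with no transient quinone that must be captured.
- Against it here: roughly four steps to the diazo compound and five more from A3 to 9, against five steps in total to 9 in the chosen plan. Acid removal of the acetals is required on a substrate with an acid-labile C2–O1 bond. The ester-to-methyl detour is needed.
- Comparison: on reliability of ring closure and of the absolute configuration at C2 the alternative is the equal of the chosen plan, and on freedom from quinone-methide scrambling during ring formation it is the better. On the endgame the two are identical. On step economy the chosen plan is markedly better.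

Key step: step 5

Remark on the chemistry: the sense of induction of a 3,3'-dibromo-BINOL catalyst on a quinone carbonyl cannot be derived from its ketone precedents. The (S)-diol is written in step 7 as the working choice, its mirror image is the immediate substitute if the pairing with the substrate bias is mismatched, and the C5 epimers of 13 are assumed separable on silica. Reagent 12 is prepared ahead of step 5 because 9 is used as soon as it is made.

## Route

Step 1
Reactants: 1 4-bromocatechol
Product: 2 4-bromo-1,2-bis(benzyloxy)benzene
Conditions: BnBr (2.3 equiv), K2CO3, DMF, 60 °C, N2
Reagents that add atoms: benzyl bromide, BrCc1ccccc1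
Why: Double Williamson etherification of the two phenoxides; the inert atmosphere prevents air oxidation of the catechol dianion.

Step 2
Reactants: 2 4-bromo-1,2-bis(benzyloxy)benzene; 3 1-(3,4,5-trimethoxyphenyl)propan-1-one
Product: 4 rac-2-[3,4-bis(benzyloxy)phenyl]-1-(3,4,5-trimethoxyphenyl)propan-1-one
Conditions: Pd(OAc)2 (2 mol%), Xantphos (3 mol%), NaOt-Bu, toluene, 80 °C
Reagents that add atoms: none
Why: Palladium-catalysed α-arylation of a ketone enolate: oxidative addition of 2 to zerovalent palladium, enolate binding and C–C reductive elimination, favoured by the wide-bite-angle ligand. The tertiary, more acidic product resists a second arylation; its stereocentre is formed racemic and is settled in step 3.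

Step 3
Reactants: 4 rac-2-[3,4-bis(benzyloxy)phenyl]-1-(3,4,5-trimethoxyphenyl)propan-1-one
Product: 5 (1S,2S)-2-[3,4-bis(benzyloxy)phenyl]-1-(3,4,5-trimethoxyphenyl)propan-1-ol
Conditions: RuCl[(S,S)-TsDPEN](p-cymene) (2 mol%), HCO2H/Et3N (1:2), DBU (0.2 equiv), DMF, 40 °C
Reagents that add atoms: none
Why: Noyori–Ikariya asymmetric transfer hydrogenation with dynamic kinetic resolution, a known route to like-configured 1,2-diarylpropan-1-ols. The amine-rich medium racemises the α-aryl ketone through its enol, and the (S,S)-ligand sets the carbinol as S as it does for aryl alkyl ketones. The catalyst reduces fastest the enantiomer in which that face is also the Felkin–Anh face (hydride anti to the α-aryl group), which fixes C2 as S.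

Step 4
Reactants: 5 (1S,2S)-2-[3,4-bis(benzyloxy)phenyl]-1-(3,4,5-trimethoxyphenyl)propan-1-ol
Product: 6 4-[(1S,2S)-1-hydroxy-1-(3,4,5-trimethoxyphenyl)propan-2-yl]benzene-1,2-diol
Conditions: H2 (1 atm), 10% Pd/C, EtOAc, rt; filtration under Ar
Reagents that add atoms: none
Why: Hydrogenolysis of aryl benzyl ethers, which in neutral ethyl acetate is much faster than cleavage of the secondary benzylic C–OH bond. The reaction is stopped at two equivalents of hydrogen, and the air-sensitive catechol is taken on at once.

Step 5
Reactants: 6 4-[(1S,2S)-1-hydroxy-1-(3,4,5-trimethoxyphenyl)propan-2-yl]benzene-1,2-diol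
Product: 9 (2S,3S)-3-methyl-2-(3,4,5-trimethoxyphenyl)-2,3-dihydro-1-benzofuran-5,6-dione, via hydroxyalkyl ortho-quinone 7 (not isolated), via dihydrobenzofuran-5,6-diol 8 (not isolated)
Conditions: NaIO4 (2 × 1.1 equiv), MeCN/aq. NaOAc–AcOH buffer (pH 5), 0 °C; cold CH2Cl2 extraction
Reagents that add atoms: none
Why: NaIO4 should oxidise the catechol of 6 through a cyclic periodate ester to the ortho-quinone 7 within seconds at 0 °C. The C1 hydroxyl then adds to the ring carbon that is ortho to the side chain and β to the remote carbonyl (the future C7a), a 5-exo-trig oxa-Michael closure that forms O1–C7a, and enolisation gives the aromatic diol 8. Carrying a third ring oxygen, 8 is more easily oxidised than 6 and is taken to 9 by the second portion of periodate or by redox exchange with 7. The closest known reaction type is the cyclodopa closure of dopaquinone, together with the lactone and chroman closures of catechols that bear carboxyl or hydroxyl side chains. No stereocentre is made: no bond to C2 or C3 is broken, so the trans (2S,3S) pair of 6 is carried over, and the branching at both chain carbons favours the folded conformer that closes. Regioselectivity for C7a over C4, the other ortho carbon, rests on C7a being a Michael β-position for a hard oxygen nucleophile whereas C4 is α to a carbonyl. Selectivity against hydration, and against tautomerisation of 7 or 9 to quinone methides that would scramble C3 or lead to an aromatic benzofuran, is sought through intramolecularity, the weakly acidic buffer, the low temperature, short contact time and immediate use of 9.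

Step 6
Reactants: 10 triisopropyl borate; 11 allylmagnesium bromide
Product: 12 diisopropyl allylboronate
Conditions: Et2O, −78 °C → rt; HCl (Et2O), 0 °C; filtration, distillation
Reagents that add atoms: none
Why: Addition of the allyl Grignard reagent to the borate gives the tetracoordinate ate complex, which anhydrous HCl cleaves to the boronic ester (known preparation); the low temperature prevents a second addition.

Step 7
Reactants: 9 (2S,3S)-3-methyl-2-(3,4,5-trimethoxyphenyl)-2,3-dihydro-1-benzofuran-5,6-dione; 12 diisopropyl allylboronate
Product: 13 (2S,3S,5R)-5-hydroxy-3-methyl-5-(prop-2-en-1-yl)-2-(3,4,5-trimethoxyphenyl)-2,3-dihydro-1-benzofuran-6(5H)-one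
Conditions: (S)-3,3'-Br2-BINOL (15 mol%), PhCF3/toluene (3:1), −35 °C; pH 7 buffer
Reagents that add atoms: none
Why: Proposed new method: exchange of one isopropoxy group of 12 for the chiral diol should give a more Lewis-acidic mixed boronate that binds the C5 carbonyl oxygen and transfers allyl through a closed six-membered chair transition state, so that addition is 1,2 and not conjugate; C5 should react in preference to C6 because C6 is deactivated as a vinylogous ester of O1, and the chiral pocket, reinforced by the C3 methyl group that screens the opposite face, should direct allyl to the face of the C2 aryl group and set C5 as R; the closest known reaction type is the 3,3'-dibromo-BINOL-catalysed asymmetric allylboration of aryl and alkenyl ketones with this boronate, which has not been shown on an ortho-quinone carbonyl.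

Step 8
Reactants: 13 (2S,3S,5R)-5-hydroxy-3-methyl-5-(prop-2-en-1-yl)-2-(3,4,5-trimethoxyphenyl)-2,3-dihydro-1-benzofuran-6(5H)-one
Product: 14 (2S,3S,5R)-5-methoxy-3-methyl-5-(prop-2-en-1-yl)-2-(3,4,5-trimethoxyphenyl)-2,3-dihydro-1-benzofuran-6(5H)-one
Conditions: MeOTf, 2,6-di-tert-butyl-4-methylpyridine, CH2Cl2, 0 °C → rt
Reagents that add atoms: methyl trifluoromethanesulfonate, COS(=O)(=O)C(F)(F)F
Why: SN2 O-methylation of the neutral tertiary hydroxyl by a hard methylating agent, with a hindered pyridine as proton scavenger (known for hindered and base-sensitive alcohols). Because no alkoxide is formed, the anionic oxy-Cope shift of the allyl group to C3a and the α-ketol shift are avoided, and C5 keeps its configuration since no bond to it is broken.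

## Compound list

1 | 4-bromocatechol | Oc1ccc(Br)cc1O | starting material
2 | 4-bromo-1,2-bis(benzyloxy)benzene | Brc1ccc(OCc2ccccc2)c(OCc2ccccc2)c1 | intermediate
3 | 1-(3,4,5-trimethoxyphenyl)propan-1-one | CCC(=O)c1cc(OC)c(OC)c(OC)c1 | starting material
4 | rac-2-[3,4-bis(benzyloxy)phenyl]-1-(3,4,5-trimethoxyphenyl)propan-1-one | CC(C(=O)c1cc(OC)c(OC)c(OC)c1)c1ccc(OCc2ccccc2)c(OCc2ccccc2)c1 | intermediate
5 | (1S,2S)-2-[3,4-bis(benzyloxy)phenyl]-1-(3,4,5-trimethoxyphenyl)propan-1-ol | O[C@H](c1cc(OC)c(OC)c(OC)c1)[C@@H](C)c1ccc(OCc2ccccc2)c(OCc2ccccc2)c1 | intermediate
6 | 4-[(1S,2S)-1-hydroxy-1-(3,4,5-trimethoxyphenyl)propan-2-yl]benzene-1,2-diol | O[C@H](c1cc(OC)c(OC)c(OC)c1)[C@@H](C)c1ccc(O)c(O)c1 | intermediate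
7 | 4-[(1S,2S)-1-hydroxy-1-(3,4,5-trimethoxyphenyl)propan-2-yl]cyclohexa-3,5-diene-1,2-dione | O[C@H](c1cc(OC)c(OC)c(OC)c1)[C@@H](C)C1=CC(=O)C(=O)C=C1 | intermediate
8 | (2S,3S)-3-methyl-2-(3,4,5-trimethoxyphenyl)-2,3-dihydro-1-benzofuran-5,6-diol | Oc1cc2c(cc1O)O[C@H](c1cc(OC)c(OC)c(OC)c1)[C@H]2C | intermediate
9 | (2S,3S)-3-methyl-2-(3,4,5-trimethoxyphenyl)-2,3-dihydro-1-benzofuran-5,6-dione | O=C1C=C2C(=CC1=O)O[C@H](c1cc(OC)c(OC)c(OC)c1)[C@H]2C | intermediate
10 | triisopropyl borate | CC(C)OB(OC(C)C)OC(C)C | starting material
11 | allylmagnesium bromide | C=CC[Mg]Br | starting material
12 | diisopropyl allylboronate | C=CCB(OC(C)C)OC(C)C | intermediate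
13 | (2S,3S,5R)-5-hydroxy-3-methyl-5-(prop-2-en-1-yl)-2-(3,4,5-trimethoxyphenyl)-2,3-dihydro-1-benzofuran-6(5H)-one | C=CC[C@@]1(O)C=C2C(=CC1=O)O[C@H](c1cc(OC)c(OC)c(OC)c1)[C@H]2C | intermediate
14 | (2S,3S,5R)-5-methoxy-3-methyl-5-(prop-2-en-1-yl)-2-(3,4,5-trimethoxyphenyl)-2,3-dihydro-1-benzofuran-6(5H)-one | C=CC[C@@]1(OC)C=C2C(=CC1=O)O[C@H](c1cc(OC)c(OC)c(OC)c1)[C@H]2C | target

## Step count and least certain steps

Total step count: 8. Longest linear sequence: 7 (steps 1, 2, 3, 4, 5, 7, 8); step 6 is a one-step side branch.

Step 7 (allyl addition to the quinone). The most likely failure is poor facial selectivity at C5. The catalyst–substrate pairing is untested on a quinone carbonyl, an uncatalysed background addition may compete, and 9 may decompose by tautomerisation before it reacts. The fallback sets out from 9 and uses known chemistry, a Barbier allylation with allyl bromide and In powder in DMF at 0 °C. Allylindium reagents add 1,2 to ortho-quinones and 1,2-diones, and the stereochemistry would rest on the substrate bias alone. The co-formed epimer (2S,3S,5S)-5-hydroxy-3-methyl-5-(prop-2-en-1-yl)-2-(3,4,5-trimethoxyphenyl)-2,3-dihydro-1-benzofuran-6(5H)-one F1 would be removed by chromatography, and the route is rejoined at 13.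

Step 5 (key step). The most likely failure is that the secondary hydroxyl adds too slowly. Tautomerisation of 7 to a quinone methide, with loss of the C3 configuration or isomerisation to a keto-catechol, or hydration of the quinone would then overtake ring closure. A later failure would be tautomerisation of 9 towards an aromatic benzofuran. The fallback forms the O1–C7a bond by cross-coupling instead of quinone capture and sets out from 4:
- NBS in MeCN at 0 °C should brominate the dialkoxyphenyl ring para to a benzyloxy group, giving rac-2-[4,5-bis(benzyloxy)-2-bromophenyl]-1-(3,4,5-trimethoxyphenyl)propan-1-one F2.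
- The transfer hydrogenation of step 3 should give (1S,2S)-2-[4,5-bis(benzyloxy)-2-bromophenyl]-1-(3,4,5-trimethoxyphenyl)propan-1-ol F3.
- Ullmann-type intramolecular etherification (CuI, 1,10-phenanthroline, Cs2CO3, toluene, 110 °C) closes the ring with retention at the carbinol, giving (2S,3S)-5,6-bis(benzyloxy)-3-methyl-2-(3,4,5-trimethoxyphenyl)-2,3-dihydro-1-benzofuran F4.
- Hydrogenolysis (H2, Pd/C, EtOAc) returns to the route at 8, which one equivalent of NaIO4 takes to 9.

Step 8 (O-methylation). The most likely failure is competing methylation of the more basic vinylogous-ester oxygen at C6, which would generate a dialkoxy-stabilised cation that can aromatise by shift or loss of a C5 substituent. The fallback sets out from 13 and replaces the uncatalysed hard electrophile by silver-assisted alkylation with a weak one: Purdie methylation with MeI and Ag2O over 4 Å molecular sieves in MeCN at rt to 40 °C. This is known for tertiary α-hydroxy carbonyl compounds and does not alkylate carbonyl oxygen. It returns directly to 14 and makes no new compound (entry F0).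

Step 3 (dynamic kinetic resolution). The most likely failure is racemisation of the α-aryl ketone being slower than reduction, so that the process degrades to a plain kinetic resolution with lower stereochemical purity, or sluggish turnover of the α-branched electron-rich ketone. The fallback sets out from 4 and separates the two tasks. Felkin–Anh-controlled reduction with K[(s-Bu)3BH] in THF at −78 °C should give the racemic like alcohol, that is 5 together with its enantiomer (1R,2R)-2-[3,4-bis(benzyloxy)phenyl]-1-(3,4,5-trimethoxyphenyl)propan-1-ol F5. Preparative chromatography on a chiral stationary phase then delivers 5, where the route is rejoined.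

## Further compounds

F1 | step 7 | (2S,3S,5S)-5-hydroxy-3-methyl-5-(prop-2-en-1-yl)-2-(3,4,5-trimethoxyphenyl)-2,3-dihydro-1-benzofuran-6(5H)-one | C=CC[C@]1(O)C=C2C(=CC1=O)O[C@H](c1cc(OC)c(OC)c(OC)c1)[C@H]2C
F2 | step 5 | rac-2-[4,5-bis(benzyloxy)-2-bromophenyl]-1-(3,4,5-trimethoxyphenyl)propan-1-one | CC(C(=O)c1cc(OC)c(OC)c(OC)c1)c1cc(OCc2ccccc2)c(OCc2ccccc2)cc1Br
F3 | step 5 | (1S,2S)-2-[4,5-bis(benzyloxy)-2-bromophenyl]-1-(3,4,5-trimethoxyphenyl)propan-1-ol | O[C@H](c1cc(OC)c(OC)c(OC)c1)[C@@H](C)c1cc(OCc2ccccc2)c(OCc2ccccc2)cc1Br
F4 | step 5 | (2S,3S)-5,6-bis(benzyloxy)-3-methyl-2-(3,4,5-trimethoxyphenyl)-2,3-dihydro-1-benzofuran | c1ccccc1COc1cc2c(cc1OCc1ccccc1)O[C@H](c1cc(OC)c(OC)c(OC)c1)[C@H]2C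
F0 | step 8 | none | none
F5 | step 3 | (1R,2R)-2-[3,4-bis(benzyloxy)phenyl]-1-(3,4,5-trimethoxyphenyl)propan-1-ol | O[C@@H](c1cc(OC)c(OC)c(OC)c1)[C@H](C)c1ccc(OCc2ccccc2)c(OCc2ccccc2)c1
A1 | alternative 1 | (6R)-6-allyl-3-ethoxy-6-methoxy-4-[(2S,3S)-3-(tert-butyldimethylsilyloxy)-3-(3,4,5-trimethoxyphenyl)propan-2-yl]cyclohexa-2,4-dien-1-one | C=CC[C@@]1(OC)C=C([C@H](C)[C@H](O[Si](C)(C)C(C)(C)C)c2cc(OC)c(OC)c(OC)c2)C(OCC)=CC1=O
A2 | alternative 2 | methyl (2S,3S)-6-(benzyloxy)-5-methoxy-2-(3,4,5-trimethoxyphenyl)-2,3-dihydro-1-benzofuran-3-carboxylate | COc1cc2c(cc1OCc1ccccc1)O[C@H](c1cc(OC)c(OC)c(OC)c1)[C@H]2C(=O)OC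
A3 | alternative 3 | methyl (2S,3R)-5,6-bis(methoxymethoxy)-2-(3,4,5-trimethoxyphenyl)-2,3-dihydro-1-benzofuran-3-carboxylate | COCOc1cc2c(cc1OCOC)O[C@H](c1cc(OC)c(OC)c(OC)c1)[C@@H]2C(=O)OC
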